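150 min is the time to hold against the life of the catalyst, so the examination begins there.

the same everywhere: free enzyme 1.1 µM; temperature 40 °C

| flask | starting material | remark | time |
|---|---|---|---|
| amber | 0.050 M | the very flask that is asked about, followed so far |  |
| violet | 0.025 M | run made earlier |  |
| flask | 0.050 M |  | 2.5 h |

| run | time / min | product / % | starting material / % |
|---|---|---|---|
| amber | 15.0 | 19 | 77 |
| amber | 30.0 | 25 | 76 |
| amber | 50.0 | 24 | 77 |
| amber | 60.0 | 25 | 74 |
| amber | 80.0 | 23 | 76 |
| amber | 90.0 | 20 | 77 |
| violet | 0.500 | 5 | 94 |
| violet | 0.833 | 7 | 90 |
| violet | 1.33 | 12 | 85 |
| violet | 2.00 | 16 | 83 |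
| violet | 4.00 | 20 | 79 |
| violet | 6.00 | 25 | 75 |

(standard deviation of a reading: 1.5 percentage points)

1. product, in percent of the starting material first charged, at 2.5 h
2. the remedy with the largest gain of product, or "none" below 2 percentage points (north-east / south-east / south-west / none)
3. product present, with what was taken out counted in, in percent of the starting material first charged, after north-east
4. product present, with what was taken out counted in, in percent of the starting material first charged, after south-west

- north-east: change nothing and wait 5.0 h more
- south-east: at 2.5 h add free enzyme, 100% of the amount charged, then wait 5.0 h
- south-west: at 2.5 h take out 90% of the product then present, then wait 5.0 h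

- product that was removed still counts
- additions bring no volume worth counting

**What do the amber readings show?** From 30.0 min to 90.0 min product shows no rise, with a mean reading of 23.4%.

**Is that an equilibrium?** I doubt it. The violet flask reads 25% at its last reading and is still rising, by 5 percentage points over its last interval, against a scatter of 1.5 points.

**Then what stops amber?** I suspect catalyst deactivation, so I measure it. In violet the rate falls from 0.0902 /min to 0.0250 /min of the charge, between interval midpoints 4.33 min apart. That gives a working half-life, the time in which the rate of a flask halves, of 2.34 min in the violet flask.

**Where is that weak?** Slowing from other causes is counted in it, and it is a violet reading applied to amber, so it is a rough figure.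

**And the count?** The amber flask has 64.1 working half-lives behind it at 150 min. I therefore expect about 23.4% now, nothing from waiting, and nothing from removing product, while added free enzyme is the option that brings working catalyst.

The forecast gave 24% now, 24% after north-east, 40% after south-west and chose south-west, holding that the same fraction at different concentrations “points to a reversible equilibrium”.

The simulation gives 23.2% now, 23.2% after north-east and 23.2% after south-west. It names south-east as best, with a gain of 6.4 points.

    starting material + free enzyme ⇌ complex (K = 13.0 /M, k = 1.87 × 10⁵ /M/s, Ea = 15.0 kJ/mol, ΔH = −35.0 kJ/mol)
    free enzyme → unfolded enzyme (k = 8.63 × 10⁻⁴ /s, Ea = 208 kJ/mol)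
    complex → spent catalyst (k = 0.0107 /s, Ea = 79.0 kJ/mol)
    complex ⇌ free enzyme + product (K = 0.0350 M, k = 204 /s, Ea = 57.0 kJ/mol, ΔH = 25.0 kJ/mol)
    (constants at 40 °C)

In the amber flask the half-life of complex by its path to spent catalyst alone, 1.1 min, and that of free enzyme by its path to unfolded enzyme alone, 13 min, are both short against 150 min. Beside my 64.1 working half-lives, the share of the catalyst still able to turn over at 150 min is 0%, with 87.3% of it spent catalyst and 12.7% unfolded enzyme. For the repeat at 25 °C, scaling my half-life with the complex loss gives 10.8 min, so 13.9 half-lives. That repeat holds 0% of its catalyst as complex and 0% as free enzyme at 150 min, with product at 31.9%.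

The earlier runs and the new flask come from a simulation for an exercise, and the scatter is random.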